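The target is a longipinane: a verbenone-type bicyclo[3.1.1]heptenone (cyclobutane ring B, enone ring C) bridged by seven-membered ring A (C5–C6–C7–C8–C9–C10–C11). Ring A is closed last through C5–C6, the bond that farnesyl diphosphate forms first. The key step exploits that quaternary C6 lies between cyclobutane carbon C5 and oxygenated C7, and that C5 and the C9 arm on C10 are cis-1,3 on ring B. A vinylketene [2+2] cycloaddition folds a trioxygenated farnesoate into a C5 cyclobutanone carrying an α-methyl enone side chain; conjugate hydride delivery creates the C6 enolate (completing the gem-dimethyl group), which adds to the strained C5 ketone.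

Key step: step 11

Numbering (longipinane, used from compound 15 on and in the Why lines): C1 ketone carbon of 26, C2=C3 (methyl C12 on C3), C4 and C11 cyclobutane bridgeheads, C5 cyclobutane CH, C6 gem-dimethyl carbon (C13, C14), C7 and C9 ester carbinols, C8 methylene, C10 quaternary cyclobutane carbon (methyl C15). Ring C = C1–C2–C3–C4–C10–C11.

Assumption 1: aldehyde 3, an industrial vitamin A building block, is taken as purchasable.
Assumption 2: the chiral bisphosphoramide (two 2,2'-bis(methylamino)-1,1'-binaphthyl phosphoryl units linked through N,N'-dimethylpentane-1,5-diamine) is available in both antipodes; step 2 uses the antipode that gives Re-face addition, step 7 the other one.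

Step 1
Reactants: 1 3-methylbut-3-en-2-one
Product: 2 2-(trimethylsilyloxy)-3-methylbuta-1,3-diene
Conditions: LiN(iPr)2, THF, −78 °C; Me3SiCl
Reagents that add atoms: chlorotrimethylsilane, C[Si](C)(C)Cl
Why: Kinetic enolisation at the only acidic position (the acetyl methyl) followed by O-silylation (silyl enol ether formation) should give the 2-silyloxydiene; no stereocentre is formed.

Step 2
Reactants: 3 (2E)-4-acetoxy-2-methylbut-2-enal; 2 2-(trimethylsilyloxy)-3-methylbuta-1,3-diene
Product: 4 (2E,4R)-4-hydroxy-3,7-dimethyl-6-oxoocta-2,7-dien-1-yl acetate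
Conditions: SiCl4, chiral bisphosphoramide (5 mol %), iPr2NEt (10 mol %), CH2Cl2, −78 °C; aq NaHCO3
Reagents that add atoms: none
Why: Lewis-base-activated SiCl4 Mukaiyama aldol, for which conjugated aldehydes are the best substrates, should add the enol ether 1,2 to the aldehyde; Re-face attack under catalyst control sets the R carbinol (future C9).

Step 3
Reactants: 4 (2E,4R)-4-hydroxy-3,7-dimethyl-6-oxoocta-2,7-dien-1-yl acetate
Product: 5 (2E,4R)-3,7-dimethyl-6-oxo-4-(triethylsilyloxy)octa-2,7-dien-1-yl acetate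
Conditions: Et3SiCl, imidazole, DMF, 0 °C
Reagents that add atoms: chlorotriethylsilane, CC[Si](CC)(CC)Cl
Why: Silyl ether protection of the secondary alcohol blocks retro-aldol and later acylation; the stereocentre is not touched.

Step 4
Reactants: 5 (2E,4R)-3,7-dimethyl-6-oxo-4-(triethylsilyloxy)octa-2,7-dien-1-yl acetate
Product: 6 (5R,6E)-8-hydroxy-2,6-dimethyl-5-(triethylsilyloxy)octa-1,6-dien-3-one
Conditions: Candida antarctica lipase B (immobilised), n-BuOH, MTBE, 30 °C
Reagents that add atoms: none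
Why: Enzymatic transesterification removes the primary allylic acetate under neutral conditions, chosen because alkoxide bases would add to the α-methyl enone or eliminate the β-silyloxy group.

Step 5
Reactants: 6 (5R,6E)-8-hydroxy-2,6-dimethyl-5-(triethylsilyloxy)octa-1,6-dien-3-one
Product: 7 (2E,4R)-3,7-dimethyl-6-oxo-4-(triethylsilyloxy)octa-2,7-dienal
Conditions: MnO2, CH2Cl2, rt
Reagents that add atoms: none
Why: Allylic alcohol oxidation with MnO2 should give the E enal without touching the silyl ether or the enone.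

Step 6
Reactants: 8 methyl 3-methylbut-2-enoate
Product: 9 1-methoxy-3-methyl-1-(tert-butyldimethylsilyloxy)buta-1,3-diene
Conditions: LiN(iPr)2, THF/DMPU, −78 °C; tBuMe2SiCl
Reagents that add atoms: tert-butylchlorodimethylsilane, CC(C)(C)[Si](C)(C)Cl
Why: γ-Deprotonation of the senecioate and O-silylation give the silyl dienol ether (vinylogous silyl ketene acetal), whose ketene acetal geometry is inconsequential.

Step 7
Reactants: 7 (2E,4R)-3,7-dimethyl-6-oxo-4-(triethylsilyloxy)octa-2,7-dienal; 9 1-methoxy-3-methyl-1-(tert-butyldimethylsilyloxy)buta-1,3-diene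
Product: 10 methyl (2E,5S,6E,8R)-5-hydroxy-3,7,11-trimethyl-10-oxo-8-(triethylsilyloxy)dodeca-2,6,11-trienoate
Conditions: SiCl4, chiral bisphosphoramide (antipode of step 2, 5 mol %), CH2Cl2, −78 °C; aq NaHCO3
Reagents that add atoms: none
Why: Vinylogous Mukaiyama aldol: the dienolate should attack through its γ-carbon the aldehyde only (ketone and enone are not activated) and give the 2E ester, while Si-face attack under catalyst control sets the 5S carbinol (future C1) independently of the remote C8 centre.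

Step 8
Reactants: 10 methyl (2E,5S,6E,8R)-5-hydroxy-3,7,11-trimethyl-10-oxo-8-(triethylsilyloxy)dodeca-2,6,11-trienoate
Product: 11 methyl (2E,5S,6E,8R)-5-(tert-butyldimethylsilyloxy)-3,7,11-trimethyl-10-oxo-8-(triethylsilyloxy)dodeca-2,6,11-trienoate
Conditions: tBuMe2SiCl, imidazole, DMF, rt
Reagents that add atoms: tert-butylchlorodimethylsilane, CC(C)(C)[Si](C)(C)Cl
Why: Silyl ether protection with a group more robust than the triethylsilyl ether, so that the two oxygens can be released separately later.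

Step 9
Reactants: 11 methyl (2E,5S,6E,8R)-5-(tert-butyldimethylsilyloxy)-3,7,11-trimethyl-10-oxo-8-(triethylsilyloxy)dodeca-2,6,11-trienoate
Product: 12 (2E,5S,6E,8R)-5-(tert-butyldimethylsilyloxy)-3,7,11-trimethyl-10-oxo-8-(triethylsilyloxy)dodeca-2,6,11-trienoic acid
Conditions: Me3SnOH, ClCH2CH2Cl, 80 °C; 0.1 M HCl wash
Reagents that add atoms: trimethyltin hydroxide, C[Sn](C)(C)O
Why: Tin hydroxide ester hydrolysis is mild enough to spare the β-silyloxy ketone, the enone and both silyl ethers.

Step 10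
Reactants: 12 (2E,5S,6E,8R)-5-(tert-butyldimethylsilyloxy)-3,7,11-trimethyl-10-oxo-8-(triethylsilyloxy)dodeca-2,6,11-trienoic acid
Product: 15 (1S,4R,9R,10R,11R)-1-(tert-butyldimethylsilyloxy)-9-(triethylsilyloxy)-5,6-secolongipina-3(12),6(13)-diene-5,7-dione, via acid chloride 13 (not isolated), via vinylketene 14 (not isolated)
Conditions: Me2C=C(Cl)NMe2, CH2Cl2, 0 °C; then slow addition to Et3N, toluene, 110 °C (high dilution)
Reagents that add atoms: none
Why: Dehydrochlorination through the γ-methyl group gives the vinylketene, whose crossed intramolecular [2+2] cycloaddition (ketene carbonyl carbon C5 to the less substituted C11, ketene α-carbon C4 to C10) closes rings B and C at once; the E alkene places the C15 methyl syn and the side chain anti to the C1–C3 bridge, and the C1 silyloxy group, which avoids both the position anti to the forming bond and the C15 methyl, should steer the ketene to the face that leaves it anti to C10.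

Step 11
Reactants: 15 (1S,4R,9R,10R,11R)-1-(tert-butyldimethylsilyloxy)-9-(triethylsilyloxy)-5,6-secolongipina-3(12),6(13)-diene-5,7-dione
Product: 17 (1S,4R,5R,9R,10R,11R)-1-(tert-butyldimethylsilyloxy)-5-hydroxy-9-(triethylsilyloxy)longipin-3(12)-en-7-one, via copper enolate 16 (not isolated)
Conditions: [(Ph3P)CuH]6 (0.4 equiv), toluene, −40 → 0 °C; aq NH4Cl
Reagents that add atoms: none
Why: Copper hydride adds hydride to the unhindered terminal carbon of the α-methyl enone, which creates the tetrasubstituted copper enolate with C6 now carrying both methyl groups and fixes the enolate away from C8. This enolate adds to the cyclobutanone carbonyl C5, a copper hydride reductive aldol cyclisation of a keto-enone whose closest relatives are the known five- and six-membered closures of this type and Reformatsky additions of α,α-dimethyl enolates to ketones. Ring A is closed by the C5–C6 bond in a 7-(enolendo)-exo-trig mode. The only new stereocentre, C5, is set by the tether: the side chain is anchored on the face of C10 anti to the C1–C3 bridge, so C6 can reach C5 only from that face and the hydroxyl ends syn to the bridge. The step needs chemoselectivity for the enone over the cyclobutanone and no proton transfer to a C8 enolate (which would close a five-membered ring); the soft hydride, the covalent copper enolate and the low temperature should secure both. Strain release at the cyclobutanone and the 1,3-diaxial proximity of C5 and the C9 arm should drive the otherwise slow seven-membered closure.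

Step 12
Reactants: 17 (1S,4R,5R,9R,10R,11R)-1-(tert-butyldimethylsilyloxy)-5-hydroxy-9-(triethylsilyloxy)longipin-3(12)-en-7-one
Product: 18 methyl (1S,4R,5R,9R,10R,11R)-1-(tert-butyldimethylsilyloxy)-7-oxo-9-(triethylsilyloxy)longipin-3(12)-en-5-yl oxalate
Conditions: ClC(=O)CO2Me, Et3N, DMAP (cat.), CH2Cl2, 0 °C
Reagents that add atoms: methyl chlorooxoacetate, COC(=O)C(=O)Cl
Why: Acylation of the tertiary cyclobutanol gives the oxalate radical precursor; elimination cannot compete because C4 and C11 are bridgeheads and C6 is quaternary.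

Step 13
Reactants: 18 methyl (1S,4R,5R,9R,10R,11R)-1-(tert-butyldimethylsilyloxy)-7-oxo-9-(triethylsilyloxy)longipin-3(12)-en-5-yl oxalate
Product: 19 (1S,4R,5S,9R,10R,11R)-1-(tert-butyldimethylsilyloxy)-9-(triethylsilyloxy)longipin-3(12)-en-7-one
Conditions: Bu3SnH (0.5 M), AIBN (cat.), toluene, 100 °C
Reagents that add atoms: none
Why: Barton–McCombie-type radical deoxygenation of the tertiary oxalate: at high tin hydride concentration the C5 radical should be reduced before it can undergo 1,2-acyl shift, and because C6 is tied into ring A on the face anti to the C1–C3 bridge hydrogen can only be delivered syn to that bridge, which gives the C5 configuration of the target.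

Step 14
Reactants: 19 (1S,4R,5S,9R,10R,11R)-1-(tert-butyldimethylsilyloxy)-9-(triethylsilyloxy)longipin-3(12)-en-7-one
Product: 20 (1S,4R,5S,9R,10R,11R)-1-(tert-butyldimethylsilyloxy)-9-hydroxylongipin-3(12)-en-7-one
Conditions: PPTS, MeOH/CH2Cl2, 0 °C → rt
Reagents that add atoms: none
Why: Acid-catalysed methanolysis should cleave the triethylsilyl ether selectively in the presence of the tert-butyldimethylsilyl ether.

Step 15
Reactants: 20 (1S,4R,5S,9R,10R,11R)-1-(tert-butyldimethylsilyloxy)-9-hydroxylongipin-3(12)-en-7-one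
Product: 21 (1S,4R,5S,7R,9R,10R,11R)-1-(tert-butyldimethylsilyloxy)longipin-3(12)-ene-7,9-diol
Conditions: Me4NBH(OAc)3, MeCN/AcOH, −30 °C
Reagents that add atoms: none
Why: Evans–Saksena reduction: the C9 alkoxy(diacetoxy)borohydride delivers hydride intramolecularly to the C7 carbonyl on its own face, so the new hydroxyl should end trans (1,3-anti) to the C9 hydroxyl (7R).

Step 16
Reactants: 21 (1S,4R,5S,7R,9R,10R,11R)-1-(tert-butyldimethylsilyloxy)longipin-3(12)-ene-7,9-diol; 22 tiglic acid [(E)-2-methylbut-2-enoic acid]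
Product: 23 (1S,4R,5S,7R,9R,10R,11R)-1-(tert-butyldimethylsilyloxy)longipin-3(12)-ene-7,9-diyl bis[(E)-2-methylbut-2-enoate]
Conditions: 22 (3 equiv), 2,4,6-Cl3C6H2COCl (3 equiv), Et3N, toluene, rt; then 21, DMAP, 80 °C
Reagents that add atoms: tiglic acid (second equivalent of 22, which supplies the second tigloyl group), C/C=C(\C)C(=O)O
Why: Yamaguchi esterification, in which two molecules of the mixed anhydride acylate the two hindered secondary alcohols at oxygen, so C7 and C9 keep their configuration, while the mixed anhydride avoids the deconjugation seen when unsaturated acid chlorides meet amine bases.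

Step 17
Reactants: 23 (1S,4R,5S,7R,9R,10R,11R)-1-(tert-butyldimethylsilyloxy)longipin-3(12)-ene-7,9-diyl bis[(E)-2-methylbut-2-enoate]
Product: 24 (1S,4R,5S,7R,9R,10R,11R)-1-hydroxylongipin-3(12)-ene-7,9-diyl bis[(E)-2-methylbut-2-enoate]
Conditions: HF·pyridine, pyridine, THF, 0 °C → rt
Reagents that add atoms: none
Why: Fluoride-mediated desilylation under buffered acidic conditions should leave the two tiglates untouched.

Step 18
Reactants: 24 (1S,4R,5S,7R,9R,10R,11R)-1-hydroxylongipin-3(12)-ene-7,9-diyl bis[(E)-2-methylbut-2-enoate]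
Product: 26 (4R,5S,7R,9R,10R,11R)-7,9-bis[(E)-2-methylbut-2-enoyloxy]longipin-2-en-1-one, via β,γ-enone 25 (not isolated)
Conditions: Dess–Martin periodinane, CH2Cl2, rt; then DBU (0.1 equiv), 0 °C
Reagents that add atoms: none
Why: Dess–Martin oxidation gives the C1 ketone, and base then moves the exocyclic double bond into conjugation, since the only enolisable position is C2 (C11 is a bridgehead), which destroys the C1 control centre and gives the 2-en-1-one.

Compound list
1 | 3-methylbut-3-en-2-one | CC(=O)C(C)=C | starting material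
2 | 2-(trimethylsilyloxy)-3-methylbuta-1,3-diene | C=C(O[Si](C)(C)C)C(C)=C | intermediate
3 | (2E)-4-acetoxy-2-methylbut-2-enal | CC(=O)OC/C=C(\C)C=O | starting material
4 | (2E,4R)-4-hydroxy-3,7-dimethyl-6-oxoocta-2,7-dien-1-yl acetate | CC(=O)OC/C=C(\C)[C@H](O)CC(=O)C(C)=C | intermediate
5 | (2E,4R)-3,7-dimethyl-6-oxo-4-(triethylsilyloxy)octa-2,7-dien-1-yl acetate | CC(=O)OC/C=C(\C)[C@H](O[Si](CC)(CC)CC)CC(=O)C(C)=C | intermediate
6 | (5R,6E)-8-hydroxy-2,6-dimethyl-5-(triethylsilyloxy)octa-1,6-dien-3-one | OC/C=C(\C)[C@H](O[Si](CC)(CC)CC)CC(=O)C(C)=C | intermediate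
7 | (2E,4R)-3,7-dimethyl-6-oxo-4-(triethylsilyloxy)octa-2,7-dienal | O=C/C=C(\C)[C@H](O[Si](CC)(CC)CC)CC(=O)C(C)=C | intermediate
8 | methyl 3-methylbut-2-enoate | COC(=O)C=C(C)C | starting material
9 | 1-methoxy-3-methyl-1-(tert-butyldimethylsilyloxy)buta-1,3-diene | COC(O[Si](C)(C)C(C)(C)C)=CC(C)=C | intermediate
10 | methyl (2E,5S,6E,8R)-5-hydroxy-3,7,11-trimethyl-10-oxo-8-(triethylsilyloxy)dodeca-2,6,11-trienoate | COC(=O)/C=C(\C)C[C@H](O)/C=C(\C)[C@H](O[Si](CC)(CC)CC)CC(=O)C(C)=C | intermediate
11 | methyl (2E,5S,6E,8R)-5-(tert-butyldimethylsilyloxy)-3,7,11-trimethyl-10-oxo-8-(triethylsilyloxy)dodeca-2,6,11-trienoate | COC(=O)/C=C(\C)C[C@H](O[Si](C)(C)C(C)(C)C)/C=C(\C)[C@H](O[Si](CC)(CC)CC)CC(=O)C(C)=C | intermediate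
12 | (2E,5S,6E,8R)-5-(tert-butyldimethylsilyloxy)-3,7,11-trimethyl-10-oxo-8-(triethylsilyloxy)dodeca-2,6,11-trienoic acid | OC(=O)/C=C(\C)C[C@H](O[Si](C)(C)C(C)(C)C)/C=C(\C)[C@H](O[Si](CC)(CC)CC)CC(=O)C(C)=C | intermediate
13 | acid chloride of 12 | ClC(=O)/C=C(\C)C[C@H](O[Si](C)(C)C(C)(C)C)/C=C(\C)[C@H](O[Si](CC)(CC)CC)CC(=O)C(C)=C | intermediate
14 | (5S,6E,8R)-5-(tert-butyldimethylsilyloxy)-7,11-dimethyl-3-methylidene-8-(triethylsilyloxy)dodeca-1,6,11-triene-1,10-dione (vinylketene) | O=C=CC(=C)C[C@H](O[Si](C)(C)C(C)(C)C)/C=C(\C)[C@H](O[Si](CC)(CC)CC)CC(=O)C(C)=C | intermediate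
15 | (1S,4R,9R,10R,11R)-1-(tert-butyldimethylsilyloxy)-9-(triethylsilyloxy)-5,6-secolongipina-3(12),6(13)-diene-5,7-dione (bicyclo[3.1.1]heptan-6-one; C15 methyl syn and C9 side chain anti to the C1–C3 bridge; OTBS anti to C10) | C=C(C)C(=O)C[C@@H](O[Si](CC)(CC)CC)[C@@]2(C)[C@@H]3[C@@H](O[Si](C)(C)C(C)(C)C)CC(=C)[C@H]2C3=O | intermediate
16 | copper enolate of 15 (C6=C7, C7–O–Cu, phosphine ligand omitted) | CC(C)=C(O[Cu])C[C@@H](O[Si](CC)(CC)CC)[C@@]2(C)[C@@H]3[C@@H](O[Si](C)(C)C(C)(C)C)CC(=C)[C@H]2C3=O | intermediate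
17 | (1S,4R,5R,9R,10R,11R)-1-(tert-butyldimethylsilyloxy)-5-hydroxy-9-(triethylsilyloxy)longipin-3(12)-en-7-one (C5-OH syn to the C1–C3 bridge) | O=C1C[C@@H](O[Si](CC)(CC)CC)[C@@]2(C)[C@@H]3[C@@H](O[Si](C)(C)C(C)(C)C)CC(=C)[C@H]2[C@]3(O)C1(C)C | intermediate
18 | methyl (1S,4R,5R,9R,10R,11R)-1-(tert-butyldimethylsilyloxy)-7-oxo-9-(triethylsilyloxy)longipin-3(12)-en-5-yl oxalate | O=C1C[C@@H](O[Si](CC)(CC)CC)[C@@]2(C)[C@@H]3[C@@H](O[Si](C)(C)C(C)(C)C)CC(=C)[C@H]2[C@]3(OC(=O)C(=O)OC)C1(C)C | intermediate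
19 | (1S,4R,5S,9R,10R,11R)-1-(tert-butyldimethylsilyloxy)-9-(triethylsilyloxy)longipin-3(12)-en-7-one | O=C1C[C@@H](O[Si](CC)(CC)CC)[C@@]2(C)[C@@H]3[C@@H](O[Si](C)(C)C(C)(C)C)CC(=C)[C@H]2[C@@H]3C1(C)C | intermediate
20 | (1S,4R,5S,9R,10R,11R)-1-(tert-butyldimethylsilyloxy)-9-hydroxylongipin-3(12)-en-7-one | O=C1C[C@@H](O)[C@@]2(C)[C@@H]3[C@@H](O[Si](C)(C)C(C)(C)C)CC(=C)[C@H]2[C@@H]3C1(C)C | intermediate
21 | (1S,4R,5S,7R,9R,10R,11R)-1-(tert-butyldimethylsilyloxy)longipin-3(12)-ene-7,9-diol | O[C@@H]1C[C@@H](O)[C@@]2(C)[C@@H]3[C@@H](O[Si](C)(C)C(C)(C)C)CC(=C)[C@H]2[C@@H]3C1(C)C | intermediate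
22 | tiglic acid, (E)-2-methylbut-2-enoic acid | C/C=C(\C)C(=O)O | starting material
23 | (1S,4R,5S,7R,9R,10R,11R)-1-(tert-butyldimethylsilyloxy)longipin-3(12)-ene-7,9-diyl bis[(E)-2-methylbut-2-enoate] | C/C=C(\C)C(=O)O[C@@H]1C[C@@H](OC(=O)/C(C)=C/C)[C@@]2(C)[C@@H]3[C@@H](O[Si](C)(C)C(C)(C)C)CC(=C)[C@H]2[C@@H]3C1(C)C | intermediate
24 | (1S,4R,5S,7R,9R,10R,11R)-1-hydroxylongipin-3(12)-ene-7,9-diyl bis[(E)-2-methylbut-2-enoate] | C/C=C(\C)C(=O)O[C@@H]1C[C@@H](OC(=O)/C(C)=C/C)[C@@]2(C)[C@@H]3[C@@H](O)CC(=C)[C@H]2[C@@H]3C1(C)C | intermediate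
25 | (4R,5S,7R,9R,10R,11R)-7,9-bis[(E)-2-methylbut-2-enoyloxy]longipin-3(12)-en-1-one | C/C=C(\C)C(=O)O[C@@H]1C[C@@H](OC(=O)/C(C)=C/C)[C@@]2(C)[C@@H]3C(=O)CC(=C)[C@H]2[C@@H]3C1(C)C | intermediate
26 | (4R,5S,7R,9R,10R,11R)-7,9-bis[(E)-2-methylbut-2-enoyloxy]longipin-2-en-1-one | C/C=C(\C)C(=O)O[C@@H]1C[C@@H](OC(=O)/C(C)=C/C)[C@@]2(C)[C@@H]3C(=O)C=C(C)[C@H]2[C@@H]3C1(C)C | target

Total step count: 18 (steps 1 and 6 prepare the two silyl nucleophiles).
Longest linear sequence: 17 steps (steps 1–5 and 7–18).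

Steps most likely to fail

1. Step 11 (key step). The seven-membered closure may be slower than protonation of the copper enolate, which would leave the saturated isopropyl ketone. Proton transfer to a C8 enolate would close a five-membered ring onto C5 instead, and 1,2-reduction of the strained ketone is a third escape. Fallback: from 15, RhCl(PPh3)3-catalysed 1,4-hydrosilylation with Et3SiH should give the isolable C6=C7 triethylsilyl enol ether F1. An intramolecular Mukaiyama aldol onto the cyclobutanone (BF3·OEt2, CH2Cl2, −78 °C), in which the ketone and not the enolate is activated, then comes back to the route at 17.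

2. Step 10. The alkene is deactivated by two allylic silyloxy groups, so cycloaddition may be slower than ketene oligomerisation. Deprotonation at the γ-methylene instead of the γ-methyl would lead to loss of the C1 silyloxy group. Facial selectivity rests on the C1 centre alone and may be poor. Fallback: from 12, coupling with pyrrolidine (EDC, HOBt, CH2Cl2) gives the pyrrolidine amide F2. Tf2O and 2,6-di-tert-butyl-4-methylpyridine in ClCH2CH2Cl generate the vinylketeniminium ion, a much stronger electrophile that should add to the alkene at or below room temperature to give the cyclobutaniminium triflate F3. Hydrolysis with aq NaHCO3 comes back to the route at 15.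

3. Step 13. The C5 radical sits β to the C7 carbonyl, so 1,2-acyl migration to C6 (contraction of ring A) may compete with hydrogen transfer. Fragmentation of the hindered oxalate may also be incomplete. Fallback: the deoxygenation is postponed until C7 is no longer a ketone. From 17, PPTS in MeOH frees the C9 hydroxyl to give the 5,9-dihydroxy ketone F4. Me4NBH(OAc)3 reduction directed by the C9 hydroxyl gives the 5,7,9-triol F5. Yamaguchi esterification with two equivalents of 22 acylates only the two secondary hydroxyls and gives the 5-hydroxy bis-tiglate F6. Methyl chlorooxoacetate (Et3N, DMAP) converts the tertiary alcohol into the oxalate F7, and Bu3SnH/AIBN (toluene, 100 °C) then comes back to the route at 23.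

Further compounds
F1 | step 11 | C6=C7 triethylsilyl enol ether of 15 | CC(C)=C(O[Si](CC)(CC)CC)C[C@@H](O[Si](CC)(CC)CC)[C@@]2(C)[C@@H]3[C@@H](O[Si](C)(C)C(C)(C)C)CC(=C)[C@H]2C3=O
F2 | step 10 | 1-[(2E,5S,6E,8R)-5-(tert-butyldimethylsilyloxy)-3,7,11-trimethyl-10-oxo-8-(triethylsilyloxy)dodeca-2,6,11-trienoyl]pyrrolidine | O=C(/C=C(\C)C[C@H](O[Si](C)(C)C(C)(C)C)/C=C(\C)[C@H](O[Si](CC)(CC)CC)CC(=O)C(C)=C)N1CCCC1
F3 | step 10 | C5 pyrrolidinium (cyclobutaniminium) triflate corresponding to 15 | C=C(C)C(=O)C[C@@H](O[Si](CC)(CC)CC)[C@@]2(C)[C@@H]3[C@@H](O[Si](C)(C)C(C)(C)C)CC(=C)[C@H]2C3=[N+]4CCCC4.[O-]S(=O)(=O)C(F)(F)F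
F4 | step 13 | (1S,4R,5R,9R,10R,11R)-1-(tert-butyldimethylsilyloxy)-5,9-dihydroxylongipin-3(12)-en-7-one | O=C1C[C@@H](O)[C@@]2(C)[C@@H]3[C@@H](O[Si](C)(C)C(C)(C)C)CC(=C)[C@H]2[C@]3(O)C1(C)C
F5 | step 13 | 1-(tert-butyldimethylsilyloxy)longipin-3(12)-ene-5,7,9-triol (7,9-trans, ring centres as in 17) | O[C@@H]1C[C@@H](O)[C@@]2(C)[C@@H]3[C@@H](O[Si](C)(C)C(C)(C)C)CC(=C)[C@H]2[C@]3(O)C1(C)C
F6 | step 13 | 1-(tert-butyldimethylsilyloxy)-5-hydroxylongipin-3(12)-ene-7,9-diyl bis[(E)-2-methylbut-2-enoate] | C/C=C(\C)C(=O)O[C@@H]1C[C@@H](OC(=O)/C(C)=C/C)[C@@]2(C)[C@@H]3[C@@H](O[Si](C)(C)C(C)(C)C)CC(=C)[C@H]2[C@]3(O)C1(C)C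
F7 | step 13 | C5 methyl oxalate of F6 | C/C=C(\C)C(=O)O[C@@H]1C[C@@H](OC(=O)/C(C)=C/C)[C@@]2(C)[C@@H]3[C@@H](O[Si](C)(C)C(C)(C)C)CC(=C)[C@H]2[C@]3(OC(=O)C(=O)OC)C1(C)C
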